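## Retrosynthetic overview

1. The dihydrofuran ring (O1–C2) is closed last: fluoride unmasks the phenols of an open-chain silylated nitro compound, nitrite leaves to give a quinone methide, and the ring A phenol closes 5-exo with C2 trans to C3.
2. C2–C3 is made by an enantioselective organocatalytic conjugate addition of a (2,4-bis-silyloxyphenyl)nitromethane to the ortho-quinone methide of ring A, released from a benzylic sulfone; this sets C3.
3. C3–C3a comes from directed ortho-lithiation of tris-MOM dihydroresveratrol between its two OMOM groups and addition to 3,5-bis(silyloxy)benzaldehyde, with MOM removal and sulfinate capture in the same pot.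
4. The aryl nitromethane comes from Pd-catalysed nitromethylation of silylated 4-bromoresorcinol.
5. Ring order: all four benzene rings are bought; the only ring formed is the dihydrofuran, in the last step.

Assumption: the target is the trans-(2S,3S) isomer as drawn; dihydroresveratrol, 3,5-dihydroxybenzaldehyde, 4-bromoresorcinol, nitromethane, the protecting-group reagents and the quinine-derived squaramide are bought.

## Route

Step 1
Reactants: 1 dihydroresveratrol (5-[2-(4-hydroxyphenyl)ethyl]benzene-1,3-diol)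
Product: 2 1,3-bis(methoxymethoxy)-5-{2-[4-(methoxymethoxy)phenyl]ethyl}benzene
Conditions: NaH (3.6 equiv), MOMCl (3.6 equiv), DMF, 0 °C → rt
Reagents that add atoms: chloromethyl methyl ether (MOMCl), COCCl
Why: Williamson-type O-alkylation of the three sodium phenoxides by MOMCl gives the tris-MOM ether, whose two OMOM groups on ring A later act as cooperating ortho-directing groups.

Step 2
Reactants: 3 3,5-dihydroxybenzaldehyde
Product: 4 3,5-bis(triisopropylsilyloxy)benzaldehyde
Conditions: TIPSCl (2.3 equiv), imidazole, DMF, rt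
Reagents that add atoms: chlorotriisopropylsilane (TIPSCl), CC(C)[Si](Cl)(C(C)C)C(C)C
Why: imidazole-promoted O-silylation of both phenols gives aryl TIPS ethers that tolerate the aryllithium addition and the acidic methanolysis of step 3 and fall to fluoride in step 7.

Step 3
Reactants: 2 1,3-bis(methoxymethoxy)-5-{2-[4-(methoxymethoxy)phenyl]ethyl}benzene; 4 3,5-bis(triisopropylsilyloxy)benzaldehyde
Product: 7 racemic 2-{[3,5-bis(triisopropylsilyloxy)phenyl](4-methylbenzenesulfonyl)methyl}-5-[2-(4-hydroxyphenyl)ethyl]benzene-1,3-diol, via aryllithium 5 (not isolated), via benzhydrol 6 (not isolated)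
Conditions: n-BuLi (1.1 equiv), THF, 0 °C; 4, −78 → 0 °C; then TolSO2Na (5 equiv), conc. HCl, MeOH, 45 °C
Reagents that add atoms: sodium 4-methylbenzenesulfinate, [Na+].Cc1ccc(cc1)S([O-])=O
Why: directed ortho-metalation at the position flanked by the two OMOM groups gives 5, its 1,2-addition to aldehyde 4 gives the silica-sensitive benzhydrol 6, and in acidic methanol the doubly ortho-oxygenated benzhydryl cation is captured at sulfur by p-toluenesulfinate (SN1 sulfone formation) while the three MOM acetals are methanolysed, the racemic sulfone carbon being flattened again in step 6.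

Step 4
Reactants: 8 4-bromoresorcinol (4-bromobenzene-1,3-diol)
Product: 9 1-bromo-2,4-bis(triisopropylsilyloxy)benzene
Conditions: TIPSCl (2.3 equiv), imidazole, DMF, rt
Reagents that add atoms: chlorotriisopropylsilane (TIPSCl), CC(C)[Si](Cl)(C(C)C)C(C)C
Why: imidazole-promoted O-silylation masks both phenols as base-robust, fluoride-labile TIPS ethers, the para one being the later trigger for loss of nitrite.

Step 5
Reactants: 9 1-bromo-2,4-bis(triisopropylsilyloxy)benzene; 10 nitromethane
Product: 11 1-(nitromethyl)-2,4-bis(triisopropylsilyloxy)benzene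
Conditions: Pd2(dba)3 (2.5 mol%), XPhos (6 mol%), Cs2CO3 (1.2 equiv), MeNO2/1,4-dioxane, 4 Å MS, 60 °C; AcOH work-up
Reagents that add atoms: none
Why: Pd-catalysed nitromethylation (cross-coupling of an aryl bromide with the nitronate of nitromethane) proceeds by oxidative addition of the C–Br bond to zerovalent palladium–XPhos, exchange of bromide for the C-bound nitronate and reductive elimination, the large excess of nitromethane suppressing a second arylation.

Step 6
Reactants: 7 racemic 2-{[3,5-bis(triisopropylsilyloxy)phenyl](4-methylbenzenesulfonyl)methyl}-5-[2-(4-hydroxyphenyl)ethyl]benzene-1,3-diol; 11 1-(nitromethyl)-2,4-bis(triisopropylsilyloxy)benzene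
Product: 13 2-{(1S)-1-[3,5-bis(triisopropylsilyloxy)phenyl]-2-[2,4-bis(triisopropylsilyloxy)phenyl]-2-nitroethyl}-5-[2-(4-hydroxyphenyl)ethyl]benzene-1,3-diol (epimer mixture at the nitro carbon), via ortho-quinone methide 12 (not isolated)
Conditions: 3-{[3,5-bis(trifluoromethyl)phenyl]amino}-4-{[(8α,9S)-6'-methoxycinchonan-9-yl]amino}cyclobut-3-ene-1,2-dione (10 mol%), 11 (1.3 equiv), aq. NaHCO3, CH2Cl2, 0 °C
Reagents that add atoms: none
Why: Proposed new method: bicarbonate-triggered 1,4-elimination of p-toluenesulfinate from 7 releases ortho-quinone methide 12 at low concentration, the quinuclidine of the bifunctional squaramide deprotonates aryl nitromethane 11 (pKa about 12 in DMSO) and holds the nitronate on the two squaramide N–H bonds while the quinuclidinium N–H binds the quinone methide carbonyl, so the nitronate carbon adds to one face of the methide carbon (Si face in the working model) and sets the diarylmethine carbon, the future C3, as S, with rearomatisation as driving force and the nitro-bearing carbon left as an epimer mixture because step 7 resets it; closest known reaction type: cinchona-squaramide-catalysed enantioselective additions of malononitrile, 1,3-dicarbonyls and Meldrum's acid to ortho-quinone methides generated from 2-(arylsulfonylalkyl)phenols under aqueous NaHCO3, together with squaramide-catalysed nitro-Michael additions.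

Step 7
Reactants: 13 2-{(1S)-1-[3,5-bis(triisopropylsilyloxy)phenyl]-2-[2,4-bis(triisopropylsilyloxy)phenyl]-2-nitroethyl}-5-[2-(4-hydroxyphenyl)ethyl]benzene-1,3-diol
Product: 16 target (2S,3S)-2-(2,4-dihydroxyphenyl)-3-(3,5-dihydroxyphenyl)-6-[2-(4-hydroxyphenyl)ethyl]-2,3-dihydro-1-benzofuran-4-ol, via hexaphenol nitro compound 14 (not isolated), via para-quinone methide 15 (not isolated)
Conditions: TBAF (5 equiv), AcOH (3 equiv), degassed THF, 0 °C → rt
Reagents that add atoms: none
Why: Proposed new method: fluoride cleaves the four aryl O–Si bonds to give 14, the freed 4-phenoxide (or 2-phenoxide) of the nitro-bearing ring expels nitrite by 1,6-elimination (the phenylogous counterpart of E1cB loss of HNO2 from β-nitro carbonyl compounds and of the sulfinate loss used in step 6, with AcOH keeping the nitro carbon from resting as the unreactive nitronate) to give quinone methide 15, and the adjacent ring A phenol closes the dihydrofuran by 5-exo oxa-1,6-addition, setting C2 trans to the untouched C3 (2S,3S) because the two aryl groups avoid each other in the closure and any cis isomer reopens to 15 and recloses to the more stable trans isomer; closest known reaction types: fluoride- or base-triggered quinone methide generation from silyloxybenzyl or hydroxybenzyl derivatives with oxa-conjugate closure to 2-aryl-2,3-dihydrobenzofurans, and Lewis-acid substitution of benzylic nitro groups.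

## Compound list

1 | dihydroresveratrol, 5-[2-(4-hydroxyphenyl)ethyl]benzene-1,3-diol | Oc1ccc(CCc2cc(O)cc(O)c2)cc1 | starting material
2 | 1,3-bis(methoxymethoxy)-5-{2-[4-(methoxymethoxy)phenyl]ethyl}benzene | COCOc1ccc(CCc2cc(OCOC)cc(OCOC)c2)cc1 | intermediate
3 | 3,5-dihydroxybenzaldehyde | O=Cc1cc(O)cc(O)c1 | starting material
4 | 3,5-bis(triisopropylsilyloxy)benzaldehyde | O=Cc1cc(O[Si](C(C)C)(C(C)C)C(C)C)cc(O[Si](C(C)C)(C(C)C)C(C)C)c1 | intermediate
5 | {2,6-bis(methoxymethoxy)-4-[2-(4-(methoxymethoxy)phenyl)ethyl]phenyl}lithium (not isolated) | [Li]c1c(OCOC)cc(CCc2ccc(OCOC)cc2)cc1OCOC | intermediate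
6 | racemic [3,5-bis(triisopropylsilyloxy)phenyl]{2,6-bis(methoxymethoxy)-4-[2-(4-(methoxymethoxy)phenyl)ethyl]phenyl}methanol (not isolated) | OC(c1cc(O[Si](C(C)C)(C(C)C)C(C)C)cc(O[Si](C(C)C)(C(C)C)C(C)C)c1)c1c(OCOC)cc(CCc2ccc(OCOC)cc2)cc1OCOC | intermediate
7 | racemic 2-{[3,5-bis(triisopropylsilyloxy)phenyl](4-methylbenzenesulfonyl)methyl}-5-[2-(4-hydroxyphenyl)ethyl]benzene-1,3-diol | Cc1ccc(cc1)S(=O)(=O)C(c1cc(O[Si](C(C)C)(C(C)C)C(C)C)cc(O[Si](C(C)C)(C(C)C)C(C)C)c1)c1c(O)cc(CCc2ccc(O)cc2)cc1O | intermediate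
8 | 4-bromoresorcinol, 4-bromobenzene-1,3-diol | Oc1ccc(Br)c(O)c1 | starting material
9 | 1-bromo-2,4-bis(triisopropylsilyloxy)benzene | Brc1ccc(O[Si](C(C)C)(C(C)C)C(C)C)cc1O[Si](C(C)C)(C(C)C)C(C)C | intermediate
10 | nitromethane | C[N+](=O)[O-] | starting material
11 | 1-(nitromethyl)-2,4-bis(triisopropylsilyloxy)benzene | [O-][N+](=O)Cc1ccc(O[Si](C(C)C)(C(C)C)C(C)C)cc1O[Si](C(C)C)(C(C)C)C(C)C | intermediate
12 | 6-{[3,5-bis(triisopropylsilyloxy)phenyl]methylidene}-5-hydroxy-3-[2-(4-hydroxyphenyl)ethyl]cyclohexa-2,4-dien-1-one, alkene geometry not defined (not isolated) | O=C1C=C(CCc2ccc(O)cc2)C=C(O)C1=Cc1cc(O[Si](C(C)C)(C(C)C)C(C)C)cc(O[Si](C(C)C)(C(C)C)C(C)C)c1 | intermediate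
13 | 2-{(1S)-1-[3,5-bis(triisopropylsilyloxy)phenyl]-2-[2,4-bis(triisopropylsilyloxy)phenyl]-2-nitroethyl}-5-[2-(4-hydroxyphenyl)ethyl]benzene-1,3-diol, epimer mixture at the nitro carbon | [O-][N+](=O)C(c1ccc(O[Si](C(C)C)(C(C)C)C(C)C)cc1O[Si](C(C)C)(C(C)C)C(C)C)[C@@H](c1cc(O[Si](C(C)C)(C(C)C)C(C)C)cc(O[Si](C(C)C)(C(C)C)C(C)C)c1)c1c(O)cc(CCc2ccc(O)cc2)cc1O | intermediate
14 | 2-[(1S)-1-(3,5-dihydroxyphenyl)-2-(2,4-dihydroxyphenyl)-2-nitroethyl]-5-[2-(4-hydroxyphenyl)ethyl]benzene-1,3-diol, epimer mixture at the nitro carbon (not isolated) | [O-][N+](=O)C(c1ccc(O)cc1O)[C@@H](c1cc(O)cc(O)c1)c1c(O)cc(CCc2ccc(O)cc2)cc1O | intermediate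
15 | 4-{(2S)-2-(3,5-dihydroxyphenyl)-2-[2,6-dihydroxy-4-(2-(4-hydroxyphenyl)ethyl)phenyl]ethylidene}-3-hydroxycyclohexa-2,5-dien-1-one, alkene geometry not defined (not isolated) | O=C1C=CC(=C[C@@H](c2cc(O)cc(O)c2)c2c(O)cc(CCc3ccc(O)cc3)cc2O)C(O)=C1 | intermediate
16 | (2S,3S)-2-(2,4-dihydroxyphenyl)-3-(3,5-dihydroxyphenyl)-6-[2-(4-hydroxyphenyl)ethyl]-2,3-dihydro-1-benzofuran-4-ol, trans | Oc1ccc(CCc2cc(O)c3c(c2)O[C@H](c2ccc(O)cc2O)[C@H]3c2cc(O)cc(O)c2)cc1 | target

## Step count and risks

Total step count: 7. Longest linear sequence: 4 (steps 1, 3, 6, 7; the branches through steps 2 and 4–5 are equally long).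

Three steps most likely to fail:

**Step 6 (proposed new step).** The risks are a racemic background addition of the sodium nitronate at the water interface, slow addition to the crowded 2,6-dioxygenated methide carbon, and erosion of ee by retro-Michael fragmentation of 13 on long exposure to base. The facial sense of the catalyst is a model and must be checked on the first run; the quinidine-derived pseudo-enantiomer is the switch if it is opposite. The fallback uses known chemistry only, sets out from 9 and 7 and comes back at 16. Bromine–lithium exchange on 9 with n-BuLi at −78 °C and trapping with paraformaldehyde gives [2,4-bis(triisopropylsilyloxy)phenyl]methanol F1. Thiolane and HBF4·OEt2 convert it into 1-{[2,4-bis(triisopropylsilyloxy)phenyl]methyl}thiolan-1-ium tetrafluoroborate F2. F2 and sulfone 7 with Cs2CO3 in CH2Cl2 undergo the established [4+1] annulation of a sulfonium ylide with the ortho-quinone methide to give racemic trans-2-[2,4-bis(triisopropylsilyloxy)phenyl]-3-[3,5-bis(triisopropylsilyloxy)phenyl]-6-[2-(4-hydroxyphenyl)ethyl]-2,3-dihydro-1-benzofuran-4-ol F3. TBAF/AcOH gives the racemic target F4, which is resolved by preparative HPLC on a polysaccharide chiral phase to give 16.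

**Step 7 (proposed new step).** The risks are that the nitro carbon rests as the nitronate so that nitrite is not expelled, that the ring A phenoxide fragments the C2–C3 bond by retro-Michael reaction (loss of ee), and that quinone methide 15 tautomerises to a triarylethene. The fallback uses known chemistry, sets out from 13 and comes back at 16. SnCl4 in CH2Cl2 at −40 °C ionises the benzylic C–NO2 bond (Lewis-acid substitution of benzylic nitro compounds), the ring A phenol traps the cation, and aqueous NaHCO3 quench gives (2S,3S)-2-[2,4-bis(triisopropylsilyloxy)phenyl]-3-[3,5-bis(triisopropylsilyloxy)phenyl]-6-[2-(4-hydroxyphenyl)ethyl]-2,3-dihydro-1-benzofuran-4-ol F5. TBAF/AcOH then removes the four silyl groups from the already closed ring to give 16.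

**Step 3.** The risks are Friedel–Crafts self-condensation of the benzhydryl cation with the free resorcinol ring during the acidic stage, and partial loss of TIPS groups. The fallback sets out from 6 and comes back at 7. The addition is quenched with water and 6 is isolated on triethylamine-deactivated silica. Dess–Martin periodinane oxidises it to [3,5-bis(triisopropylsilyloxy)phenyl]{2,6-bis(methoxymethoxy)-4-[2-(4-(methoxymethoxy)phenyl)ethyl]phenyl}methanone F6, which cannot ionise. HCl in MeOH removes the three MOM groups to give [3,5-bis(triisopropylsilyloxy)phenyl]{2,6-dihydroxy-4-[2-(4-hydroxyphenyl)ethyl]phenyl}methanone F7. NaBH4 reduces it to racemic 2-{[3,5-bis(triisopropylsilyloxy)phenyl](hydroxy)methyl}-5-[2-(4-hydroxyphenyl)ethyl]benzene-1,3-diol F8. 4-Methylbenzenesulfinic acid in CH2Cl2 at rt then gives 7 under much milder acid.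

## Further compounds

F1 | step 6 | [2,4-bis(triisopropylsilyloxy)phenyl]methanol | OCc1ccc(O[Si](C(C)C)(C(C)C)C(C)C)cc1O[Si](C(C)C)(C(C)C)C(C)C
F2 | step 6 | 1-{[2,4-bis(triisopropylsilyloxy)phenyl]methyl}thiolan-1-ium tetrafluoroborate | F[B-](F)(F)F.CC(C)[Si](Oc1ccc(C[S+]2CCCC2)c(O[Si](C(C)C)(C(C)C)C(C)C)c1)(C(C)C)C(C)C
F3 | step 6 | racemic trans-2-[2,4-bis(triisopropylsilyloxy)phenyl]-3-[3,5-bis(triisopropylsilyloxy)phenyl]-6-[2-(4-hydroxyphenyl)ethyl]-2,3-dihydro-1-benzofuran-4-ol (both enantiomers written) | Oc1ccc(CCc2cc(O)c3c(c2)O[C@H](c2ccc(O[Si](C(C)C)(C(C)C)C(C)C)cc2O[Si](C(C)C)(C(C)C)C(C)C)[C@H]3c2cc(O[Si](C(C)C)(C(C)C)C(C)C)cc(O[Si](C(C)C)(C(C)C)C(C)C)c2)cc1.Oc1ccc(CCc2cc(O)c3c(c2)O[C@@H](c2ccc(O[Si](C(C)C)(C(C)C)C(C)C)cc2O[Si](C(C)C)(C(C)C)C(C)C)[C@@H]3c2cc(O[Si](C(C)C)(C(C)C)C(C)C)cc(O[Si](C(C)C)(C(C)C)C(C)C)c2)cc1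
F4 | step 6 | racemic trans-2-(2,4-dihydroxyphenyl)-3-(3,5-dihydroxyphenyl)-6-[2-(4-hydroxyphenyl)ethyl]-2,3-dihydro-1-benzofuran-4-ol (both enantiomers written) | Oc1ccc(CCc2cc(O)c3c(c2)O[C@H](c2ccc(O)cc2O)[C@H]3c2cc(O)cc(O)c2)cc1.Oc1ccc(CCc2cc(O)c3c(c2)O[C@@H](c2ccc(O)cc2O)[C@@H]3c2cc(O)cc(O)c2)cc1
F5 | step 7 | (2S,3S)-2-[2,4-bis(triisopropylsilyloxy)phenyl]-3-[3,5-bis(triisopropylsilyloxy)phenyl]-6-[2-(4-hydroxyphenyl)ethyl]-2,3-dihydro-1-benzofuran-4-ol | Oc1ccc(CCc2cc(O)c3c(c2)O[C@H](c2ccc(O[Si](C(C)C)(C(C)C)C(C)C)cc2O[Si](C(C)C)(C(C)C)C(C)C)[C@H]3c2cc(O[Si](C(C)C)(C(C)C)C(C)C)cc(O[Si](C(C)C)(C(C)C)C(C)C)c2)cc1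
F6 | step 3 | [3,5-bis(triisopropylsilyloxy)phenyl]{2,6-bis(methoxymethoxy)-4-[2-(4-(methoxymethoxy)phenyl)ethyl]phenyl}methanone | O=C(c1cc(O[Si](C(C)C)(C(C)C)C(C)C)cc(O[Si](C(C)C)(C(C)C)C(C)C)c1)c1c(OCOC)cc(CCc2ccc(OCOC)cc2)cc1OCOC
F7 | step 3 | [3,5-bis(triisopropylsilyloxy)phenyl]{2,6-dihydroxy-4-[2-(4-hydroxyphenyl)ethyl]phenyl}methanone | O=C(c1cc(O[Si](C(C)C)(C(C)C)C(C)C)cc(O[Si](C(C)C)(C(C)C)C(C)C)c1)c1c(O)cc(CCc2ccc(O)cc2)cc1O
F8 | step 3 | racemic 2-{[3,5-bis(triisopropylsilyloxy)phenyl](hydroxy)methyl}-5-[2-(4-hydroxyphenyl)ethyl]benzene-1,3-diol | OC(c1cc(O[Si](C(C)C)(C(C)C)C(C)C)cc(O[Si](C(C)C)(C(C)C)C(C)C)c1)c1c(O)cc(CCc2ccc(O)cc2)cc1O
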